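The isoflavone is disconnected at both bonds of C4. This carbonyl carbon bridges only C4a of ring A and the aryl-bearing C3, so it can be delivered as carbon monoxide. A palladium-catalysed carbonylative Suzuki–Miyaura coupling unites a symmetric ring A iodide (2-iodo-5-methoxyresorcinol diacetate), CO and a ring B 1-arylvinyl pinacolboronate that already carries the prenyl group and two MOM ethers. One operation forms C4a–C4 and C4–C3 and gives an acyclic α-aryl enone. Acetate methanolysis then frees two equivalent phenols: one closes the pyranone ring by oxa-Michael addition, the other becomes 5-OH. Dehydrogenation across C2–C3 and MOM removal complete the route.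

Key step: step 10

Assumption: C3 of the isoflavanone is formed racemic and is erased by the dehydrogenation, so no stereocontrol is needed. The iodine of the ring A partner must sit between the two oxygens that become O1 and 5-OH, para to the methoxy group. Ring B must carry the vinyl group ortho to one MOM ether and the prenyl group ortho to the other. The structures below were drawn to these requirements.

Step 1
Reactants: 1 5-methoxyresorcinol
Product: 2 1-methoxy-3,5-bis(methoxymethoxy)benzene
Conditions: NaH, MOMCl, DMF, 0 °C to rt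
Reagents that add atoms: chloromethyl methyl ether, COCCl
Why: Williamson-type O-alkylation of both phenoxides with the hard electrophile MOMCl should give the bis-acetal, which then serves as the directing group for lithiation.

Step 2
Reactants: 2 1-methoxy-3,5-bis(methoxymethoxy)benzene
Product: 4 2-iodo-5-methoxy-1,3-bis(methoxymethoxy)benzene, via aryllithium 3 (not isolated)
Conditions: n-BuLi, THF, 0 °C; I2, −78 °C to rt
Reagents that add atoms: iodine, II
Why: Directed ortho-metalation should occur at C2 because this position lies between two chelating OMOM groups, which outrank the OMOM/OMe pair flanking C4 and C6, and iodine then quenches the aryllithium to the symmetric iodide.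

Step 3
Reactants: 4 2-iodo-5-methoxy-1,3-bis(methoxymethoxy)benzene
Product: 5 2-iodo-5-methoxybenzene-1,3-diol
Conditions: HCl (1.25 M in MeOH), rt
Reagents that add atoms: none
Why: Acid-catalysed acetal methanolysis at room temperature should remove both MOM groups while the aryl methyl ether and the C–I bond stay untouched.

Step 4
Reactants: 5 2-iodo-5-methoxybenzene-1,3-diol
Product: 6 2-iodo-5-methoxy-1,3-phenylene diacetate
Conditions: Ac2O, pyridine, DMAP (cat.), CH2Cl2, rt
Reagents that add atoms: acetic anhydride, CC(=O)OC(C)=O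
Why: DMAP-catalysed O-acylation installs two base-labile masks that are orthogonal to the acid-labile MOM ethers of ring B and leave the aryl iodide doubly ortho-substituted.

Step 5
Reactants: 7 4,6-dibromoresorcinol
Product: 8 1,5-dibromo-2,4-bis(methoxymethoxy)benzene
Conditions: NaH, MOMCl, DMF, 0 °C to rt
Reagents that add atoms: chloromethyl methyl ether, COCCl
Why: Williamson-type O-alkylation of both phenoxides protects ring B as acetals that tolerate the organolithium, palladium and basic steps that follow.

Step 6
Reactants: 8 1,5-dibromo-2,4-bis(methoxymethoxy)benzene; 9 1-bromo-3-methylbut-2-ene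
Product: 11 1-bromo-2,4-bis(methoxymethoxy)-5-(3-methylbut-2-enyl)benzene, via monolithiated bromoarene 10 (not isolated)
Conditions: n-BuLi (1.0 equiv), THF, −78 °C; CuBr·SMe2 (0.2 equiv); 9, −78 °C to rt
Reagents that add atoms: 1-bromo-3-methylbut-2-ene (9), CC(C)=CCBr
Why: Bromine–lithium exchange at one of the two equivalent C–Br bonds gives an ortho-alkoxy-stabilised aryllithium, and its copper-mediated SN2 allylation by the primary prenyl bromide should place the prenyl group, the hindered tertiary terminus disfavouring SN2′ attack.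

Step 7
Reactants: 11 1-bromo-2,4-bis(methoxymethoxy)-5-(3-methylbut-2-enyl)benzene; 12 N-methoxy-N-methylacetamide
Product: 15 1-[2,4-bis(methoxymethoxy)-5-(3-methylbut-2-enyl)phenyl]ethanone, via aryllithium 13 (not isolated), via tetrahedral lithium adduct 14 (not isolated)
Conditions: n-BuLi, THF, −78 °C; 12, −78 to 0 °C; aq. NH4Cl
Reagents that add atoms: N-methoxy-N-methylacetamide (12), CON(C)C(C)=O
Why: A second bromine–lithium exchange followed by Weinreb amide acylation should stop at the ketone stage, because the chelated tetrahedral adduct only collapses on aqueous quench.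

Step 8
Reactants: 15 1-[2,4-bis(methoxymethoxy)-5-(3-methylbut-2-enyl)phenyl]ethanone
Product: 17 1-[2,4-bis(methoxymethoxy)-5-(3-methylbut-2-enyl)phenyl]ethenyl trifluoromethanesulfonate, via potassium enolate 16 (not isolated)
Conditions: KN(SiMe3)2, THF, −78 °C; PhNTf2, −78 to 0 °C; filtration through Et3N-deactivated silica
Reagents that add atoms: N-phenylbis(trifluoromethanesulfonimide), O=S(=O)(N(c1ccccc1)S(=O)(=O)C(F)(F)F)C(F)(F)F
Why: Deprotonation at the only enolisable position (the methyl group) and O-sulfonylation of the potassium enolate is standard enol triflate formation and fixes the position of the future C2=C3 carbons.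

Step 9
Reactants: 17 1-[2,4-bis(methoxymethoxy)-5-(3-methylbut-2-enyl)phenyl]ethenyl trifluoromethanesulfonate; 18 bis(pinacolato)diboron
Product: 19 2-{1-[2,4-bis(methoxymethoxy)-5-(3-methylbut-2-enyl)phenyl]ethenyl}-4,4,5,5-tetramethyl-1,3,2-dioxaborolane
Conditions: PdCl2(PPh3)2 (3 mol %), PPh3 (6 mol %), KOPh, toluene, 50 °C
Reagents that add atoms: bis(pinacolato)diboron (18), CC1(C)OB(OC1(C)C)B1OC(C)(C)C(C)(C)O1
Why: Miyaura borylation of an alkenyl triflate (oxidative addition of zerovalent palladium, phenoxide-assisted transmetalation with the diboron reagent, reductive elimination) should give the 1-arylvinyl boronate under conditions that leave the MOM ethers and the prenyl olefin alone.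

Step 10
Reactants: 6 2-iodo-5-methoxy-1,3-phenylene diacetate; 19 2-{1-[2,4-bis(methoxymethoxy)-5-(3-methylbut-2-enyl)phenyl]ethenyl}-4,4,5,5-tetramethyl-1,3,2-dioxaborolane; 20 carbon monoxide
Product: 21 2-{2-[2,4-bis(methoxymethoxy)-5-(3-methylbut-2-enyl)phenyl]prop-2-enoyl}-5-methoxy-1,3-phenylene diacetate
Conditions: PdCl2(dppf) (5 mol %), K2CO3 (anhydrous, 3 equiv), CO (5 bar), anisole, 80 °C
Reagents that add atoms: carbon monoxide (20), [C-]#[O+]
Why: Zerovalent palladium generated from PdCl2(dppf) inserts into the C–I bond of 6, CO migrates into the aryl–palladium bond to give an aroyl–palladium species, and base-assisted transmetalation with alkenylboronate 19 followed by reductive elimination creates C4a–C4 and C4–C3. This is a carbonylative Suzuki–Miyaura coupling of an aryl iodide with an alkenylboronate to an aryl vinyl ketone, a known reaction type. No ring closes and no stereocentre is formed; the enone stays acyclic because both ring A oxygens are still acetylated. The selectivity needed is CO insertion ahead of direct aryl–alkenyl coupling: the two ortho acetoxy groups slow transmetalation at the aryl–palladium stage, the electron-rich aryl group migrates readily to CO, and CO pressure keeps the acyl species populated. Anhydrous carbonate in anisole should limit acetate loss, and an acetate cleaved after the coupling only anticipates step 11.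

Step 11
Reactants: 21 2-{2-[2,4-bis(methoxymethoxy)-5-(3-methylbut-2-enyl)phenyl]prop-2-enoyl}-5-methoxy-1,3-phenylene diacetate
Product: 23 (±)-5-hydroxy-7-methoxy-3-[2,4-bis(methoxymethoxy)-5-(3-methylbut-2-enyl)phenyl]-2,3-dihydro-4H-chromen-4-one, via dihydroxy enone 22 (not isolated)
Conditions: K2CO3 (0.5 equiv), MeOH/THF, 0 °C to rt; aq. NH4Cl
Reagents that add atoms: none
Why: Methoxide-mediated transesterification frees both phenols and the phenoxide should add to the enone terminus in a 6-endo-trig oxa-Michael closure; ring A is symmetric, so either oxygen gives the same chromanone while the other stays as the hydrogen-bonded 5-OH, and C3 is formed racemic and removed in step 12.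

Step 12
Reactants: 23 (±)-5-hydroxy-7-methoxy-3-[2,4-bis(methoxymethoxy)-5-(3-methylbut-2-enyl)phenyl]-2,3-dihydro-4H-chromen-4-one
Product: 27 5-hydroxy-7-methoxy-3-[2,4-bis(methoxymethoxy)-5-(3-methylbut-2-enyl)phenyl]-4H-chromen-4-one, via dilithium enolate 24 (not isolated), via C3 selenide 25 (not isolated), via selenoxide 26 (not isolated)
Conditions: LiN(SiMe3)2 (2.3 equiv), THF, −78 °C; PhSeCl (1.05 equiv), −78 °C; aq. NaHCO3; NaIO4, THF/MeOH/H2O, 0 °C to rt
Reagents that add atoms: none
Why: α-Selenenylation of the ketone enolate at the acidic benzylic C3, periodate oxidation and selenoxide syn-elimination, which can only take a hydrogen from C2, should give the C2=C3 double bond without a quinone or peroxide oxidant that would attack the prenyl group or the electron-rich ring B.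

Step 13
Reactants: 27 5-hydroxy-7-methoxy-3-[2,4-bis(methoxymethoxy)-5-(3-methylbut-2-enyl)phenyl]-4H-chromen-4-one
Product: 28 Isopoegin B, 3-[2,4-dihydroxy-5-(3-methylbut-2-enyl)phenyl]-5-hydroxy-7-methoxy-4H-chromen-4-one
Conditions: HCl (1.25 M in MeOH), MeOH/THF, 35 °C
Reagents that add atoms: none
Why: Mild acid-catalysed acetal methanolysis should free the two ring B phenols, while the prenyl olefin, which cyclises onto the neighbouring phenol only under forcing acid, is preserved.

Compound list
1 | 5-methoxyresorcinol (5-methoxybenzene-1,3-diol) | COc1cc(O)cc(O)c1 | starting material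
2 | 1-methoxy-3,5-bis(methoxymethoxy)benzene | COCOc1cc(OC)cc(OCOC)c1 | intermediate
3 | [4-methoxy-2,6-bis(methoxymethoxy)phenyl]lithium | [Li]c1c(OCOC)cc(OC)cc1OCOC | intermediate
4 | 2-iodo-5-methoxy-1,3-bis(methoxymethoxy)benzene | COCOc1cc(OC)cc(OCOC)c1I | intermediate
5 | 2-iodo-5-methoxybenzene-1,3-diol | COc1cc(O)c(I)c(O)c1 | intermediate
6 | 2-iodo-5-methoxy-1,3-phenylene diacetate | COc1cc(OC(C)=O)c(I)c(OC(C)=O)c1 | intermediate
7 | 4,6-dibromoresorcinol (4,6-dibromobenzene-1,3-diol) | Oc1cc(O)c(Br)cc1Br | starting material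
8 | 1,5-dibromo-2,4-bis(methoxymethoxy)benzene | COCOc1cc(OCOC)c(Br)cc1Br | intermediate
9 | 1-bromo-3-methylbut-2-ene | CC(C)=CCBr | starting material
10 | [5-bromo-2,4-bis(methoxymethoxy)phenyl]lithium | COCOc1cc(OCOC)c(Br)cc1[Li] | intermediate
11 | 1-bromo-2,4-bis(methoxymethoxy)-5-(3-methylbut-2-enyl)benzene | COCOc1cc(OCOC)c(CC=C(C)C)cc1Br | intermediate
12 | N-methoxy-N-methylacetamide | CON(C)C(C)=O | starting material
13 | [2,4-bis(methoxymethoxy)-5-(3-methylbut-2-enyl)phenyl]lithium | COCOc1cc(OCOC)c(CC=C(C)C)cc1[Li] | intermediate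
14 | lithium 1-[2,4-bis(methoxymethoxy)-5-(3-methylbut-2-enyl)phenyl]-1-[methoxy(methyl)amino]ethanolate | COCOc1cc(OCOC)c(CC=C(C)C)cc1C(C)(O[Li])N(C)OC | intermediate
15 | 1-[2,4-bis(methoxymethoxy)-5-(3-methylbut-2-enyl)phenyl]ethanone | CC(=O)c1cc(CC=C(C)C)c(OCOC)cc1OCOC | intermediate
16 | potassium 1-[2,4-bis(methoxymethoxy)-5-(3-methylbut-2-enyl)phenyl]ethenolate | C=C(O[K])c1cc(CC=C(C)C)c(OCOC)cc1OCOC | intermediate
17 | 1-[2,4-bis(methoxymethoxy)-5-(3-methylbut-2-enyl)phenyl]ethenyl trifluoromethanesulfonate | C=C(OS(=O)(=O)C(F)(F)F)c1cc(CC=C(C)C)c(OCOC)cc1OCOC | intermediate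
18 | bis(pinacolato)diboron | CC1(C)OB(OC1(C)C)B1OC(C)(C)C(C)(C)O1 | starting material
19 | 2-{1-[2,4-bis(methoxymethoxy)-5-(3-methylbut-2-enyl)phenyl]ethenyl}-4,4,5,5-tetramethyl-1,3,2-dioxaborolane | C=C(B1OC(C)(C)C(C)(C)O1)c1cc(CC=C(C)C)c(OCOC)cc1OCOC | intermediate
20 | carbon monoxide | [C-]#[O+] | starting material
21 | 2-{2-[2,4-bis(methoxymethoxy)-5-(3-methylbut-2-enyl)phenyl]prop-2-enoyl}-5-methoxy-1,3-phenylene diacetate | COc1cc(OC(C)=O)c(C(=O)C(=C)c2cc(CC=C(C)C)c(OCOC)cc2OCOC)c(OC(C)=O)c1 | intermediate
22 | 1-(2,6-dihydroxy-4-methoxyphenyl)-2-[2,4-bis(methoxymethoxy)-5-(3-methylbut-2-enyl)phenyl]prop-2-en-1-one | COc1cc(O)c(C(=O)C(=C)c2cc(CC=C(C)C)c(OCOC)cc2OCOC)c(O)c1 | intermediate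
23 | (±)-5-hydroxy-7-methoxy-3-[2,4-bis(methoxymethoxy)-5-(3-methylbut-2-enyl)phenyl]-2,3-dihydro-4H-chromen-4-one (racemic at C3) | COc1cc(O)c2c(c1)OCC(c1cc(CC=C(C)C)c(OCOC)cc1OCOC)C2=O | intermediate
24 | dilithium enolate-phenoxide of 23 | COc1cc(O[Li])c2c(c1)OCC(c1cc(CC=C(C)C)c(OCOC)cc1OCOC)=C2O[Li] | intermediate
25 | (±)-5-hydroxy-7-methoxy-3-(phenylselanyl)-3-[2,4-bis(methoxymethoxy)-5-(3-methylbut-2-enyl)phenyl]-2,3-dihydro-4H-chromen-4-one (racemic) | COc1cc(O)c2c(c1)OCC([Se]c1ccccc1)(c1cc(CC=C(C)C)c(OCOC)cc1OCOC)C2=O | intermediate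
26 | selenoxide of 25 (mixture of diastereomers at selenium, racemic) | COc1cc(O)c2c(c1)OCC([Se](=O)c1ccccc1)(c1cc(CC=C(C)C)c(OCOC)cc1OCOC)C2=O | intermediate
27 | 5-hydroxy-7-methoxy-3-[2,4-bis(methoxymethoxy)-5-(3-methylbut-2-enyl)phenyl]-4H-chromen-4-one | COc1cc(O)c2c(=O)c(-c3cc(CC=C(C)C)c(OCOC)cc3OCOC)coc2c1 | intermediate
28 | Isopoegin B, 3-[2,4-dihydroxy-5-(3-methylbut-2-enyl)phenyl]-5-hydroxy-7-methoxy-4H-chromen-4-one | COc1cc(O)c2c(=O)c(-c3cc(CC=C(C)C)c(O)cc3O)coc2c1 | target

Total step count: 13. Longest linear sequence: 9 steps (steps 5 to 13, from 7); the ring A branch (steps 1 to 4) joins at step 10.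

Steps most likely to fail

Step 10. Transmetalation of the crowded, doubly ortho-substituted aroyl–palladium intermediate with the α-branched alkenylboronate may be too slow. Protodeboronation, direct non-carbonylative coupling or base-induced acetate loss before coupling could then take over. The fallback forms the two bonds to C4 in separate operations. Iodide 6 would be formylated under neutral reductive carbonylation conditions (Pd(PPh3)4, CO 3 bar, Bu3SnH added slowly, toluene, 50 °C) to 2-formyl-5-methoxy-1,3-phenylene diacetate F1. A Nozaki–Hiyama–Kishi coupling of enol triflate 17 with F1 (CrCl2, NiCl2 cat., DMF, rt), which tolerates aryl acetates, would give racemic 2-{1-hydroxy-2-[2,4-bis(methoxymethoxy)-5-(3-methylbut-2-enyl)phenyl]prop-2-enyl}-5-methoxy-1,3-phenylene diacetate F2. Prompt Dess–Martin oxidation (NaHCO3, CH2Cl2, 0 °C) would return the route to enone 21.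

Step 12. The dianion may open by β-elimination of the ring oxygen (retro-oxa-Michael) before selenium is captured, or the selenium electrophile may react at C6/C8 of the electron-rich ring A or at the prenyl olefin. The fallback drops enolate chemistry and dehydrogenates the neutral ketone 23 through its enol with 2-iodoxybenzoic acid (DMSO/toluene, 65 °C). This needs no strong base and leads directly to 27; no new compound is made (F0). Quinone oxidants are excluded in either case, because hydride abstraction from the benzylic, allylic CH2 of the prenyl group on the dialkoxyarene would compete.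

Step 8. The electron-rich α-aryl vinyl triflate may ionise or hydrolyse during work-up and chromatography, returning ketone 15. The fallback is a Shapiro sequence from 15. Condensation with 2,4,6-triisopropylbenzenesulfonohydrazide (THF, rt) would give the sulfonylhydrazone N'-{1-[2,4-bis(methoxymethoxy)-5-(3-methylbut-2-enyl)phenyl]ethylidene}-2,4,6-triisopropylbenzenesulfonohydrazide F3. Treatment with n-BuLi (2.05 equiv, THF, −78 to 0 °C) would release nitrogen and sulfinate to give {1-[2,4-bis(methoxymethoxy)-5-(3-methylbut-2-enyl)phenyl]ethenyl}lithium F4. Trapping at −78 °C with 2-isopropoxy-4,4,5,5-tetramethyl-1,3,2-dioxaborolane would return the route at boronate 19, bypassing 17 and step 9.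

Further compounds
F1 | step 10 | 2-formyl-5-methoxy-1,3-phenylene diacetate | COc1cc(OC(C)=O)c(C=O)c(OC(C)=O)c1
F2 | step 10 | (±)-2-{1-hydroxy-2-[2,4-bis(methoxymethoxy)-5-(3-methylbut-2-enyl)phenyl]prop-2-enyl}-5-methoxy-1,3-phenylene diacetate | COc1cc(OC(C)=O)c(C(O)C(=C)c2cc(CC=C(C)C)c(OCOC)cc2OCOC)c(OC(C)=O)c1
F0 | step 12 | none | none
F3 | step 8 | (E)-N'-{1-[2,4-bis(methoxymethoxy)-5-(3-methylbut-2-enyl)phenyl]ethylidene}-2,4,6-triisopropylbenzenesulfonohydrazide | C/C(=N\NS(=O)(=O)c1c(C(C)C)cc(C(C)C)cc1C(C)C)c1cc(CC=C(C)C)c(OCOC)cc1OCOC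
F4 | step 8 | {1-[2,4-bis(methoxymethoxy)-5-(3-methylbut-2-enyl)phenyl]ethenyl}lithium | [Li]C(=C)c1cc(CC=C(C)C)c(OCOC)cc1OCOC
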